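All runs are simulated on assumed constants.

The noon and summer flasks are the runs so far, and a row of new charges of X is to be read at the asked time.

| flask | X | J | remark | time |
|---|---|---|---|---|
| noon | 0.093 M | 8.7 mM (held) | run made earlier |  |
| summer | 0.40 M | 8.7 mM (held) | run made earlier |  |
| south-west | 0.12 M | 8.7 mM (held) |  | 3.0 min |
| south | 0.20 M | 8.7 mM (held) |  | 3.0 min |
| north | 0.30 M | 8.7 mM (held) |  | 3.0 min |
| east | 0.50 M | 8.7 mM (held) |  | 3.0 min |

- noon (time / s: D / %): 20.0: 13; 40.0: 38; 60.0: 60; 80.0: 76; 120: 87
- summer (time / s: D / %): 10.0: 0; 25.0: 3; 40.0: 3; 60.0: 9; 90.0: 12; 120: 13

(standard deviation of a reading: 1.5 percentage points)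

- X is a solid; its amount is given per volume of the solution
- at the start none of J is in solution
- at the start none of X is in solution
- "hardly changes" means that all values lie within two and a half points (for a concentration: within two and a half percent of the largest)

- [D] at the end for south-west, south, north, east, in this order
- the shape of the row from first to last (rises all the way / falls, then rises / hardly changes / rises, then falls / falls all the way)

The noon flask makes D at 1.09 mM/s between 20.0 s and 60.0 s, and this reckoning takes that as the starting rate at any charge. The noon rate later falls to 0.256 mM/s, a factor 4.26, with 87 % of its charge already D. The summer flask, charged 4.30 times as high as noon, reads 13 % of its charge as D at 120 s, or 0.0520 M, less than the 0.0809 M that the noon flask reads at that time.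

So this reckoning reads the summer shortfall as a drain on D, pseudo-first-order at fixed cX, and assumes that making and drain balance at the summer reading. Setting it against the making rate gives 0.0525 /M/s per unit of cX. With the drain matching the making rate, X goes at 2 times that rate, or 0.392 M in the asked time. Taking cX as roughly 0.5 of the charge over the run, this balance estimates cD as 2 times the making rate over the drain constant and the charge.

The crossing charge, at which that estimate equals the charge itself, is 0.204 M. Below it this reckoning takes the charge as the limit, and above it takes the crossing charge squared over the charge as an estimate of cD at the asked time. South-west then gives about 0.104 M at the noon yield, south about 0.174 M, north 0.139 M and east 0.0832 M: a row that rises, then falls.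

The forecast differs, with 0.1 M, 0.09 M, 0.07 M, 0.045 M and falls all the way, in its words “I expect a steady fall”.

    G + D → Z (k = 0.0310 /M/s)
    J ⇌ L, rate k2*(csat - [L]) (kL = 0.750 /s)
    X + D → E (k = 0.120 /M/s)
    X ⇌ G, rate k4*(cs4 - [G]) while solid is left; crystals form when [G] > cs4 (solubility = 0.150 M, k = 0.0170 /s)
    G + L → D (k = 4.20 /M/s)

The flasks give 0.0988 M, 0.129 M, 0.138 M and 0.0860 M, so the row rises, then falls. The half-life of D by the loss of X + D to E alone, the other concentrations as charged in south-west, is 0.80 min, shorter than the 3.0 min of the run. The row turns at 0.28 M, a factor 1.40 above the crossing charge. For east, the crossing charge squared over the charge gives 0.0832 M, and the east flask holds 0.0860 M of D with 7.78 % of its X still solid.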